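(All runs were computed with made-up constants; noise was put on by code.)

Chemist, one flask stands stalled before you, the north-west run, and an earlier run, east, lies beside it.

| setting | north-west | east | flask |
|---|---|---|---|
| starting material | 0.20 mM | 0.20 mM | 0.20 mM |
| reagent | 0.18 mM | 0.090 mM | 0.180 mM |
| free catalyst | 10 µM | 10 µM | 10 µM |
| temperature | 90 °C | 75 °C | 90 °C |
| remark | the very flask that is asked about, followed so far | run made earlier |  |
| time |  |  | 40 min |

| run | time / min | target / % | starting material / % |
|---|---|---|---|
| north-west | 2.00 | 71.9 | 27.9 |
| north-west | 6.00 | 74.1 | 24.2 |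
| north-west | 12.0 | 74.4 | 24.6 |
| north-west | 15.0 | 74.8 | 24.8 |
| north-west | 25.0 | 75.0 | 24.6 |
| north-west | 30.0 | 74.0 | 23.5 |
| north-west | 40.0 | 74.5 | 24.3 |
| east | 2.00 | 37.1 | 61.4 |
| east | 3.00 | 40.6 | 57.2 |
| east | 5.00 | 42.9 | 55.6 |
| east | 6.00 | 42.9 | 55.5 |
| east | 8.00 | 42.5 | 55.9 |
| east | 10.0 | 43.0 | 55.1 |
| east | 12.0 | 44.6 | 54.9 |

(readings scatter by 0.5 percentage points)

- alder: at 40 min add free catalyst, 100 % of the amount charged, then wait 40 min
- birch: at 40 min add reagent, 100 % of the amount charged, then wait 40 min
- elm: at 40 min raise the temperature by 20 K, then wait 40 min
- ash: change nothing and wait 40 min more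
- cedar: at 40 min take out 90 % of the target then present, then wait 40 min

- target taken out counts as made
- reactions considered so far: catalyst intermediate C -> free catalyst + target; free catalyst + target -> spent catalyst B; starting material + catalyst intermediate A <-> catalyst intermediate B; catalyst intermediate B <-> catalyst intermediate C; free catalyst -> spent catalyst A; reagent + free catalyst -> catalyst intermediate A
- additions bring no volume worth counting

- target, in percent of the starting material first charged, at 40 min
- what to do for the largest gain in target; "none" if nothing gains more than 2 percentage points (alder / birch / elm / ash / cedar / none)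
- target present, with what was taken out counted in, in percent of the starting material first charged, after alder
- target present, with what was taken out counted in, in percent of the starting material first charged, after cedar

Read the north-west flask first. Target stands at 71.9 % after 2.00 min and at 74.5 % at 40.0 min, so take that last reading for "now". Guess that a charge ran out, then test it. Starting material reads 24.3 %. Reagent is not read, so count one reagent per target: 0.149 mM made from 0.18 mM leaves 0.0310 mM. Both remain, so drop the guess. Guess equilibrium next. But catalyst intermediate C gives target by a one-way step, so drop that too. Guess that the free catalyst died. The east run does not object: its target reads 42.5 % to 43.0 % from 5.00 min to 10.0 min, about 2 percentage points under the 45.0 % its reagent allows, so there reagent is the limiting reagent.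

Now count. The north-west flask gave 14.9 turnovers per catalyst. An equal fresh charge at that count could make 0.149 mM, more than the 0.0310 mM of reagent, and alder would use up the reagent. Object: a catalyst need not have a fixed count. Free catalyst either takes reagent or dies, and taking reagent slows as [reagent] falls. So let catalyst lost per target go as one over [reagent], and integrate. Logarithms appear: the ln of [reagent] at the start over [reagent] at the end equals a constant times the free catalyst charged. The north-west flask gives 1.76, so the constant is 176 mM⁻¹. Call it the reach, the fall in ln[reagent] per amount of free catalyst charged.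

Apply it to alder: the gain is 13 points. Object again. The north-west balance reads 1.2 points short. If each spent catalyst B holds one target, that is 24.0 % of the catalyst charged. In a second round target stands at twice its first-round mean, so double that exit. The reach shrinks to 142 mM⁻¹, the gain to 12 points, and alder ends near 86.2 %. Commit to alder, since that gain clears the 2 points bar. Expect nothing from the other options, and expect cedar to stay at 74.5 %, with target taken out counted in.

The forecast, a point below my figure for alder, says 74.5 % now, alder, 85 % after alder and 74.5 % after cedar, holding that “Catalyst loss per turnover rises as reagent falls”. The flask gives 74.5 %, alder with a gain of 9.5 points, 84.0 % after alder and 74.5 % after cedar.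

    catalyst intermediate C → free catalyst + target (k = 1.20 s⁻¹, Ea = 79.0 kJ mol⁻¹)
    free catalyst + target → spent catalyst B (k = 79.0 M⁻¹ s⁻¹, Ea = 46.0 kJ mol⁻¹)
    starting material + catalyst intermediate A ⇌ catalyst intermediate B (K = 1.10 × 10⁵ M⁻¹, k = 48000 M⁻¹ s⁻¹, Ea = 41.0 kJ mol⁻¹, ΔH = −34.0 kJ mol⁻¹)
    catalyst intermediate B ⇌ catalyst intermediate C (K = 2.40, k = 1.30 s⁻¹, Ea = 84.0 kJ mol⁻¹, ΔH = 12.0 kJ mol⁻¹)
    free catalyst → spent catalyst A (k = 0.0230 s⁻¹, Ea = 105 kJ mol⁻¹)
    reagent + free catalyst → catalyst intermediate A (k = 5600 M⁻¹ s⁻¹, Ea = 30.0 kJ mol⁻¹)
    (constants at 90 °C)

At the start, free catalyst goes to reagent 44 times as fast as to spent catalyst A. By 20.0 min free catalyst stands at 0 %, with 75.6 % of the catalyst as spent catalyst A and 24.4 % as spent catalyst B, while 24 % of starting material and 16 % of reagent remain. Read from alder's net gain, the second charge shows a reach of 95.5 mM⁻¹. For the same flask with 0.0025 mM of free catalyst, the first reach puts reagent at 64.4 % of its charge; it stands at 59 %, with target at 37.2 %.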